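## Structural features

The target is a 2-aryl-3-(hydroxymethyl)-2,3-dihydrobenzofuran. Ring A (3,4,5-trimethoxyphenyl) sits on C7, and ring B is fused to the five-membered ring through C3' (bonded to C8) and C4' (bonded to the ring oxygen). Ring B also carries a methoxy group at C5' and an (E)-3-hydroxypropenyl chain at C1', so it is a 1,3,4,5-tetrasubstituted benzene. C7 (R) and C8 (S) are neighbouring sp3 stereocentres, with ring A and the C9 hydroxymethyl group trans across the ring. The C7–O bond is a benzylic ether on a very electron-rich arene and ionises under acid; the cinnamyl alcohol is sensitive to acid, oxidants and hydrogenation; and the two primary alcohols (C9, C9') must not be confused. The real difficulty is to fix the absolute and relative configuration of C7 and C8 while two aryl–C(sp3) bonds are made, and to reach the substitution pattern of ring B without ambiguity. The key step uses the fact that C7 and C8 are adjacent, each bonded to one arene (C1 of ring A on C7, C3' of ring B on C8), with oxygen on C7: a C7=C8 alkenyl boron unit can take up both arenes in one stereospecific anti addition, and the C7–B bond stands in for the later C7–O bond. Because the ring oxygen on C4' is para to C1', a carbonyl group at C1' can first activate a C4' fluoride for ring closure and then be grown into the side chain.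

## Logic of the disconnections

**21 from 20.** Only the O–Si bond at C9 is cut. Keeping C9–O masked to the end means the two primary alcohols never need to be told apart, and fluoride is a reagent that spares both the C7 benzylic ether and the allylic alcohol. The demand is a silyl group that survives every earlier step.

**20 from 16 through 19, 18 and 17.** C7'=C8' is cut as an olefination, and C9' and C7' are returned to the ester level, so the whole side chain shrinks to the ester carbon on C1' of 16. That ester is not dead weight: it is the group that makes the ring closure possible. The forward steps must oxidise only the benzylic alcohol of 17 and give the E alkene, which a stabilised ylide does.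

**16 from 15.** The O–C4' bond is cut, leaving a C7 alcohol and a C4' fluoride para to the ester. The ring is thereby opened to an acyclic 1,2-diaryl-1,3-diol derivative whose two stereocentres are not touched by the closure (the bond is made at the aryl carbon). The demand is that the C7 alkoxide, and not O9, attacks; this requires that the silyl group on O9 does not migrate.

**15 from 14.** C7–O is exchanged for C7–B. This turns C7 into a carbon that can be built by a boron-based C–C bond formation. The oxidation must go with retention and must not hydrolyse the methyl ester.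

**14 from 6, 12 and 10 through 13.** C7–C1 and C8–C3' are cut together. All three pieces are flat: an (E)-alkenyl boronic ester, an aryllithium and an aryl triflate. Two bonds and both stereocentres come from one catalytic step. The demand is that the 1,2-shift in 13 outruns direct transfer of a group from boron to palladium. For a β-substituted alkene this is not secured with a pinacol ester, so 6 carries the hindered diol 2 on boron.

**6 from 4 and 2 through 5; 4 from 3; 2 from 1.** The C7–B bond is cut back to a terminal alkyne (syn hydroboration gives the E alkene), and the boron ligand is exchanged afterwards. The O9 silyl group in 4 is triisopropylsilyl rather than tert-butyldimethylsilyl, in view of the alkoxide step from 15 to 16.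

**10 from 9, 8 and 7.** The O–S bond and then the C3'–O bond are cut, the latter back to a C–H bond next to fluorine. 7 is bought as the methyl ester, so no esterification is needed. The demand is regioselective C–H borylation: of the three C–H bonds of 7, only the one next to fluorine is sterically open.

**12 from 11.** The C–Li bond comes from bromine–lithium exchange. The bromide released must be kept from poisoning the cationic palladium catalyst.

## Other disconnections considered

**Alternative 1:** The cut is the O–C7 bond, with C7 taken back to a methylene group, so the precursor is the 1,2-diarylpropane A2, in which only C8 is stereogenic. In the forward step Ag2O would oxidise the syringyl phenol of A2 to a para-quinone methide at C7, and the ring B phenol would add to C7 in a 5-exo sense to give A1.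

- In its favour: it follows the biogenetic pattern, it is mild, and it needs neither a fluoride nor an activating group on ring B. Addition to a quinone methide is reversible, so the more stable trans ring can be reached by equilibration. The aryl bromide of A1 would take the three-carbon chain by a Heck reaction.
- Against it here: C8 of A2 must be made as a single enantiomer by a separate asymmetric step (an auxiliary-controlled alkylation would be the obvious choice), which costs several steps. A2 has two free phenols of which only one should be oxidised. A1 lacks the C4 methyl ether, so a methylation must follow. C7 is set only by relay from C8.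
- Comparison: the chosen plan sets both centres at once under catalyst control from three flat pieces; the alternative sets one centre early and relays the second. Quinone methide chemistry is simpler in reagents but opens phenol-oxidation side paths; the conjunctive coupling is more demanding but stereospecific. In step count the route to A2 is likely to be longer than the routes to the three coupling partners.
- Where the alternative is the better: the ring closure needs no fluoride activation, the trans selectivity can correct itself, and after ring closure a Heck reaction plus a reduction is shorter than the ester-to-allylic-alcohol sequence of the chosen plan.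

**Alternative 2:** The cuts are C3'–C2' and C4'–C5', so ring B is taken apart and the dihydrofuran is kept as the cyclic silyl ketene acetal A4, which already carries C7 and C8. In the forward step A4 and the bromopyrone A5 would undergo an inverse-demand [4+2] cycloaddition (the nucleophilic C3' bonding to C6 of the pyrone); loss of CO2 and of silanol would then aromatise ring B to give A3.

- In its favour: the substitution pattern of ring B is fixed by the pyrone and not by the selectivity of an arene functionalisation. The C–O bond of the dihydrofuran is present from the start, so there is no ring-closing substitution and no question of silyl migration. Aromatisation is a strong driving force.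
- Against it here: the trans-disubstituted lactone behind A4 needs its own enantioselective synthesis of both centres. A3 carries bromine where the target has the C5' methoxy group, so a copper-catalysed methoxylation must follow. The ester of A3 then has to go through the same reduction, oxidation, olefination and reduction as in the chosen plan.
- Comparison: both plans end at a 5-carboxylate and share the same endgame. The alternative builds an arene de novo by a pericyclic step that needs heat; the chosen plan joins existing arenes by catalysis. The alternative is longer by the lactone synthesis and the methoxylation.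
- Where the alternative is the equal or the better: regiocontrol on ring B, and the absence of any alkoxide ring closure.

**Alternative 3:** The cuts are C8–C3' and C9–O; the precursor is the aryl iodide A7, an aryl ether of an enantioenriched allylic alcohol that holds C7. In the forward step Bu3SnH would generate the C3' aryl radical, 5-exo-trig addition to the vinyl group would form C8–C3' and close the ring, and the nitroxide A8 would capture the C9 radical to give A6.

- In its favour: the C9 oxygen is installed in the ring-forming step. Ring B comes from a cheap, fully substituted iodophenol with no regiochemical question. No organolithium and no precious metal are needed.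
- Against it here: C8 is set by substrate control in an irreversible radical addition, so the trans preference is kinetic and cannot be corrected afterwards. Making the aryl ether of an electron-rich, secondary benzylic allylic alcohol without loss of enantiopurity or allylic transposition is delicate, and such ethers are prone to ionisation and sigmatropic rearrangement on heating. Tin residues have to be removed, and the N–O bond has to be cleaved in an extra step.
- Comparison: the alternative fixes one centre beforehand and the other by substrate control; the chosen plan fixes both by ligand control and stereospecific anti addition. Radical chain chemistry stands against a two-electron metallate shift. The step count would probably be equal or slightly lower for the alternative.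
- Where the alternative is the equal or the better: step count and the unambiguous source of ring B. It is the weaker plan on stereocontrol at C8.

Key step: step 6

**Remarks on the chemistry (assumptions and design changes).**
- The stereochemical bookkeeping was checked: anti addition to the E alkene, C–B oxidation with retention, and substitution at the aryl carbon C4' lead to the 7R,8S trans ring.
- Boron carries the "mac" diol 2 and not pinacol: with a β-substituent on the alkene, a pinacol ate complex is prone to direct transmetalation (Suzuki–Miyaura coupling) in place of the 1,2-shift. B(mac) below means the cyclic boronic ester of diol 2.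
- O9 carries triisopropylsilyl and not tert-butyldimethylsilyl, to suppress O-to-O silyl transfer at the alkoxide stage.
- MandyPhos here means 1,1'-bis[bis(4-methoxy-3,5-dimethylphenyl)phosphino]-2,2'-bis[(R)-(dimethylamino)(phenyl)methyl]ferrocene, written as its (Sp,Sp) form. It is assumed that this hand delivers 7R; if the sense of induction on this substrate should be the opposite, the mirror-image ligand would be used with no other change.

## Route

Step 1
Reactants: 1 acenaphthoquinone (acenaphthylene-1,2-dione)
Product: 2 cis-1,2-dimethyl-1,2-dihydroacenaphthylene-1,2-diol (meso "mac" diol)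
Conditions: AlMe3 (3 equiv), toluene, 0 °C to rt; aq. potassium sodium tartrate; recrystallisation
Reagents that add atoms: trimethylaluminium, C[Al](C)C
Why: Twofold 1,2-addition of methyl to the 1,2-diketone; the second methyl should enter anti to the bulky aluminium alkoxide formed first, which leads to the cis (meso) diol. Any trans diol would be removed on crystallisation and cannot form a five-membered boronate in any case.

Step 2
Reactants: 3 propargyl alcohol (prop-2-yn-1-ol)
Product: 4 triisopropyl(prop-2-yn-1-yloxy)silane
Conditions: i-Pr3SiCl, imidazole, CH2Cl2, 0 °C to rt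
Reagents that add atoms: chlorotriisopropylsilane, CC(C)[Si](Cl)(C(C)C)C(C)C
Why: Standard silylation of a primary alcohol. The triisopropylsilyl ether is the silyl ether least given to O-to-O migration, which matters in step 8.

Step 3
Reactants: 4 triisopropyl(prop-2-yn-1-yloxy)silane; 2 cis-1,2-dimethyl-1,2-dihydroacenaphthylene-1,2-diol
Product: 6 (E)-triisopropyl{[3-(cis-6b,9a-dimethyl-6b,9a-dihydroacenaphtho[1,2-d][1,3,2]dioxaborol-8-yl)prop-2-en-1-yl]oxy}silane (the alkenyl B(mac) ester), via catechol alkenylboronate 5 (not isolated)
Conditions: catecholborane (1.1 equiv), Cy2BH (10 mol%), THF, rt; then 2 (1.0 equiv), rt; aq. NaHCO3 wash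
Reagents that add atoms: catecholborane, B1Oc2ccccc2O1
Why: Syn hydroboration of the terminal alkyne places boron on the terminal carbon and gives the E alkene. Boronic ester exchange then replaces catechol by the tertiary cis diol 2, which forms the more stable ester, and the catechol is washed out with base.

Step 4
Reactants: 7 methyl 4-fluoro-3-methoxybenzoate
Product: 9 methyl 4-fluoro-3-hydroxy-5-methoxybenzoate, via aryl pinacol boronate 8 (not isolated)
Conditions: B2pin2 (0.6 equiv), [Ir(OMe)(cod)]2 (1.5 mol%), 4,4'-di-tert-butyl-2,2'-bipyridine (3 mol%), THF, 80 °C; then KHSO5 (as 2KHSO5·KHSO4·K2SO4), acetone–H2O, rt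
Reagents that add atoms: bis(pinacolato)diboron, CC1(C)OB(OC1(C)C)B1OC(C)(C)C(C)(C)O1 (boron of 8); potassium peroxymonosulfate, [K+].[O-]S(=O)(=O)OO (oxygen of 9)
Why: Iridium-catalysed C–H borylation is governed by sterics and tolerates a fluorine neighbour: C2–H lies between two substituents, C6–H is next to the ester, and only C5–H (the future C3'), next to the small fluorine, is open. Oxidation of the C–B bond in the same flask gives the phenol (one-pot borylation–oxidation).

Step 5
Reactants: 9 methyl 4-fluoro-3-hydroxy-5-methoxybenzoate
Product: 10 methyl 4-fluoro-3-methoxy-5-(trifluoromethylsulfonyloxy)benzoate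
Conditions: Tf2O, pyridine, CH2Cl2, 0 °C
Reagents that add atoms: trifluoromethanesulfonic anhydride, O=S(=O)(OS(=O)(=O)C(F)(F)F)C(F)(F)F
Why: O-Sulfonylation of a phenol; ester, fluoride and methyl ether are inert.

Step 6
Reactants: 11 5-bromo-1,2,3-trimethoxybenzene; 6 alkenyl B(mac) ester; 10 methyl 4-fluoro-3-methoxy-5-(trifluoromethylsulfonyloxy)benzoate
Product: 14 methyl 4-fluoro-3-methoxy-5-[(2S,3R)-3-B(mac)-3-(3,4,5-trimethoxyphenyl)-1-(triisopropylsilyloxy)propan-2-yl]benzoate (anti adduct; 7R,8S in lignan numbering), via (3,4,5-trimethoxyphenyl)lithium 12 (not isolated), via lithium boron ate complex 13 (not isolated)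
Conditions: 11 (1.05 equiv), t-BuLi (2.1 equiv), Et2O, −78 °C; 6 (1.0 equiv), −78 °C to rt; solvent change to THF; 10 (1.2 equiv), Pd(OAc)2 (3 mol%), (Sp,Sp)-MandyPhos (3.6 mol%), KOTf (2 equiv), 60 °C
Reagents that add atoms: none
Why: Bromine–lithium exchange gives 12, which adds to the boron of 6 to form the four-coordinate ate complex 13. Zerovalent palladium, formed from Pd(OAc)2 and the bisphosphine, inserts into the C–OTf bond of 10 and gives a cationic aryl complex of divalent palladium that binds the C7=C8 π bond of 13. Binding triggers the 1,2-shift of the trimethoxyphenyl group from boron to C7 on the face opposite to palladium (C7–C1 formed, C8–Pd formed), and reductive elimination then makes C8–C3'; no ring is closed. The closest known reaction type is the palladium-catalysed enantioselective conjunctive cross-coupling of β-substituted alkenyl boron ate complexes with aryl triflates. The absolute configuration of C7 and C8 is set by the chiral bisphosphine, which selects the alkene face that palladium binds; their relative configuration follows stereospecifically from anti addition across the E alkene. The step needs the metallate shift to beat direct transmetalation, which the hindered diol of 2 on boron secures, and it needs reductive elimination to beat β-hydride loss, which the chelating ligand favours. The ate complex carries no free aryllithium, so the methyl ester of 10 is not attacked, and KOTf removes the bromide that would otherwise block the cationic palladium centre.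

Step 7
Reactants: 14 conjunctive coupling product
Product: 15 methyl 4-fluoro-3-[(1R,2S)-1-hydroxy-1-(3,4,5-trimethoxyphenyl)-3-(triisopropylsilyloxy)propan-2-yl]-5-methoxybenzoate
Conditions: NaBO3·4H2O (5 equiv), THF–H2O (1:1), rt
Reagents that add atoms: sodium perborate (used as the tetrahydrate), [Na+].[O-]OB=O
Why: Oxidation of the C–B bond by a hydroperoxide equivalent: C7 shifts from boron to oxygen with retention, so 7R is kept. The mildly basic perborate should spare the methyl ester and the aryl fluoride.

Step 8
Reactants: 15 hydroxy fluoro ester
Product: 16 methyl (2R,3S)-7-methoxy-2-(3,4,5-trimethoxyphenyl)-3-(triisopropylsilyloxymethyl)-2,3-dihydrobenzofuran-5-carboxylate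
Conditions: KN(SiMe3)2 (1.05 equiv), THF (0.03 M), 0 °C to rt
Reagents that add atoms: none
Why: Intramolecular nucleophilic aromatic substitution (addition–elimination, 5-exo): the C7 alkoxide attacks C4', whose fluoride is activated by the para ester. No bond to C7 or C8 is broken, so the anti adduct becomes the trans ring, and a non-nucleophilic amide base avoids transesterification.

Step 9
Reactants: 16 dihydrobenzofuran ester
Product: 17 [(2R,3S)-7-methoxy-2-(3,4,5-trimethoxyphenyl)-3-(triisopropylsilyloxymethyl)-2,3-dihydrobenzofuran-5-yl]methanol
Conditions: i-Bu2AlH (2.5 equiv), CH2Cl2, −78 to 0 °C; aq. potassium sodium tartrate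
Reagents that add atoms: none
Why: Hydride reduction of the aryl ester to the benzylic alcohol; the silyl ether and the cyclic benzylic ether are inert to the reagent.

Step 10
Reactants: 17 benzylic alcohol
Product: 19 ethyl (E)-3-[(2R,3S)-7-methoxy-2-(3,4,5-trimethoxyphenyl)-3-(triisopropylsilyloxymethyl)-2,3-dihydrobenzofuran-5-yl]prop-2-enoate, via aldehyde 18 (not isolated)
Conditions: MnO2 (15 equiv), Ph3P=CHCO2Et (1.3 equiv), CH2Cl2, rt to 40 °C
Reagents that add atoms: ethyl (triphenylphosphoranylidene)acetate, CCOC(=O)C=P(c1ccccc1)(c1ccccc1)c1ccccc1
Why: Tandem oxidation–Wittig reaction: activated MnO2 oxidises only the benzylic alcohol, and the stabilised ylide traps the aldehyde as it forms. Stabilised ylides give the E enoate.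

Step 11
Reactants: 19 ethyl enoate
Product: 20 (E)-3-[(2R,3S)-7-methoxy-2-(3,4,5-trimethoxyphenyl)-3-(triisopropylsilyloxymethyl)-2,3-dihydrobenzofuran-5-yl]prop-2-en-1-ol
Conditions: i-Bu2AlH (2.5 equiv), CH2Cl2, −78 °C
Reagents that add atoms: none
Why: 1,2-Reduction of the α,β-unsaturated ester to the allylic alcohol; the alkene geometry is not affected.

Step 12
Reactants: 20 silyl-protected diol
Product: 21 (7R,8S,7'E)-3,4,5,5'-tetramethoxy-4',7-epoxy-8,3'-neolign-7'-ene-9,9'-diol (target)
Conditions: Bu4NF (1.5 equiv), THF, 0 °C to rt
Reagents that add atoms: none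
Why: Fluoride cleaves the Si–O bond; the non-acidic medium leaves the C7 benzylic ether and the cinnamyl alcohol untouched.

## Compound list

1 | acenaphthoquinone | O=C1C(=O)c2cccc3cccc1c23 | starting material
2 | cis-1,2-dimethyl-1,2-dihydroacenaphthylene-1,2-diol (mac diol) | C[C@]1(O)c2cccc3cccc(c23)[C@@]1(C)O | intermediate
3 | propargyl alcohol | C#CCO | starting material
4 | triisopropyl(prop-2-yn-1-yloxy)silane | C#CCO[Si](C(C)C)(C(C)C)C(C)C | intermediate
5 | (E)-2-[3-(triisopropylsilyloxy)prop-1-en-1-yl]-1,3,2-benzodioxaborole | CC(C)[Si](C(C)C)(C(C)C)OC/C=C/B1Oc2ccccc2O1 | intermediate (not isolated)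
6 | (E)-triisopropyl{[3-(cis-6b,9a-dimethyl-6b,9a-dihydroacenaphtho[1,2-d][1,3,2]dioxaborol-8-yl)prop-2-en-1-yl]oxy}silane | CC(C)[Si](C(C)C)(C(C)C)OC/C=C/B1O[C@@]2(C)c3cccc4cccc(c34)[C@@]2(C)O1 | intermediate
7 | methyl 4-fluoro-3-methoxybenzoate | COc1cc(C(=O)OC)ccc1F | starting material
8 | methyl 4-fluoro-3-methoxy-5-(4,4,5,5-tetramethyl-1,3,2-dioxaborolan-2-yl)benzoate | COc1cc(C(=O)OC)cc(B2OC(C)(C)C(C)(C)O2)c1F | intermediate (not isolated)
9 | methyl 4-fluoro-3-hydroxy-5-methoxybenzoate | COc1cc(C(=O)OC)cc(O)c1F | intermediate
10 | methyl 4-fluoro-3-methoxy-5-(trifluoromethylsulfonyloxy)benzoate | COc1cc(C(=O)OC)cc(OS(=O)(=O)C(F)(F)F)c1F | intermediate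
11 | 5-bromo-1,2,3-trimethoxybenzene | COc1cc(Br)cc(OC)c1OC | starting material
12 | (3,4,5-trimethoxyphenyl)lithium | [Li]c1cc(OC)c(OC)c(OC)c1 | intermediate (not isolated)
13 | lithium (E)-alkenyl(3,4,5-trimethoxyphenyl)borate of diol 2 (ate complex) | [Li+].COc1cc([B-]2(/C=C/CO[Si](C(C)C)(C(C)C)C(C)C)O[C@@]3(C)c4cccc5cccc(c45)[C@@]3(C)O2)cc(OC)c1OC | intermediate (not isolated)
14 | methyl 4-fluoro-3-methoxy-5-[(2S,3R)-3-B(mac)-3-(3,4,5-trimethoxyphenyl)-1-(triisopropylsilyloxy)propan-2-yl]benzoate | COc1cc([C@H](B2O[C@@]3(C)c4cccc5cccc(c45)[C@@]3(C)O2)[C@H](CO[Si](C(C)C)(C(C)C)C(C)C)c2cc(C(=O)OC)cc(OC)c2F)cc(OC)c1OC | intermediate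
15 | methyl 4-fluoro-3-[(1R,2S)-1-hydroxy-1-(3,4,5-trimethoxyphenyl)-3-(triisopropylsilyloxy)propan-2-yl]-5-methoxybenzoate | COc1cc([C@H](O)[C@H](CO[Si](C(C)C)(C(C)C)C(C)C)c2cc(C(=O)OC)cc(OC)c2F)cc(OC)c1OC | intermediate
16 | methyl (2R,3S)-7-methoxy-2-(3,4,5-trimethoxyphenyl)-3-(triisopropylsilyloxymethyl)-2,3-dihydrobenzofuran-5-carboxylate | COc1cc([C@@H]2Oc3c(OC)cc(C(=O)OC)cc3[C@H]2CO[Si](C(C)C)(C(C)C)C(C)C)cc(OC)c1OC | intermediate
17 | [(2R,3S)-7-methoxy-2-(3,4,5-trimethoxyphenyl)-3-(triisopropylsilyloxymethyl)-2,3-dihydrobenzofuran-5-yl]methanol | COc1cc([C@@H]2Oc3c(OC)cc(CO)cc3[C@H]2CO[Si](C(C)C)(C(C)C)C(C)C)cc(OC)c1OC | intermediate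
18 | (2R,3S)-7-methoxy-2-(3,4,5-trimethoxyphenyl)-3-(triisopropylsilyloxymethyl)-2,3-dihydrobenzofuran-5-carbaldehyde | COc1cc([C@@H]2Oc3c(OC)cc(C=O)cc3[C@H]2CO[Si](C(C)C)(C(C)C)C(C)C)cc(OC)c1OC | intermediate (not isolated)
19 | ethyl (E)-3-[(2R,3S)-7-methoxy-2-(3,4,5-trimethoxyphenyl)-3-(triisopropylsilyloxymethyl)-2,3-dihydrobenzofuran-5-yl]prop-2-enoate | COc1cc([C@@H]2Oc3c(OC)cc(/C=C/C(=O)OCC)cc3[C@H]2CO[Si](C(C)C)(C(C)C)C(C)C)cc(OC)c1OC | intermediate
20 | (E)-3-[(2R,3S)-7-methoxy-2-(3,4,5-trimethoxyphenyl)-3-(triisopropylsilyloxymethyl)-2,3-dihydrobenzofuran-5-yl]prop-2-en-1-ol | COc1cc([C@@H]2Oc3c(OC)cc(/C=C/CO)cc3[C@H]2CO[Si](C(C)C)(C(C)C)C(C)C)cc(OC)c1OC | intermediate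
21 | (7R,8S,7'E)-3,4,5,5'-tetramethoxy-4',7-epoxy-8,3'-neolign-7'-ene-9,9'-diol | COc1cc([C@@H]2Oc3c(OC)cc(/C=C/CO)cc3[C@H]2CO)cc(OC)c1OC | target

## Step count and least certain steps

Total: 12 steps. Longest linear sequence: 9 steps (from 3 through steps 2, 3, 6–12; the sequences from 1 and from 7 are equally long).

**Step 6 (key step).**
- What may go wrong: direct transfer of an aryl or alkenyl group from boron to palladium, giving simple cross-coupling in place of the metallate shift; β-hydride or β-silyloxy elimination from the C8–palladium intermediate, which has the C9 silyloxymethyl group next to it; inhibition of the cationic catalyst by bromide; and weaker face selection with an ortho-fluoro, ester-bearing electrophile.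
- Fallback (sets out from 10, returns at 15): an auxiliary-controlled syn aldol route. Negishi-type coupling of 10 with BrZnCH2CO2t-Bu (Pd2(dba)3, XPhos, THF) would give methyl 3-(2-tert-butoxy-2-oxoethyl)-4-fluoro-5-methoxybenzoate F1. CF3CO2H in CH2Cl2 would cleave only the tert-butyl ester to 2-[2-fluoro-3-methoxy-5-(methoxycarbonyl)phenyl]acetic acid F2. Its mixed pivalic anhydride would acylate lithiated (R)-4-benzyloxazolidin-2-one to the N-arylacetyl oxazolidinone F3. The Z boron enolate of F3 (Bu2BOTf, i-Pr2NEt, CH2Cl2, −78 °C) would add to 3,4,5-trimethoxybenzaldehyde to give the syn aldol adduct F4, with both centres set by the auxiliary. NaBH4 in THF–H2O would remove the auxiliary reductively without touching the aryl ester and give methyl 3-[(1R,2S)-1,3-dihydroxy-1-(3,4,5-trimethoxyphenyl)propan-2-yl]-4-fluoro-5-methoxybenzoate F5. Silylation of the primary hydroxyl alone (i-Pr3SiCl, imidazole) would give 15.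

**Step 8.**
- What may go wrong: transfer of the silyl group from O9 to the C7 alkoxide, followed by closure through O9 (also a 5-exo process) to the wrong dihydrobenzofuran; intermolecular attack of the alkoxide on the ester if the substitution is slow.
- Fallback (sets out from 15, returns at 16): replace the silyl group by one that cannot migrate. Bu4NF would give the diol F5. Tritylation of the primary hydroxyl (Ph3CCl, pyridine) would give methyl 4-fluoro-3-[(1R,2S)-1-hydroxy-1-(3,4,5-trimethoxyphenyl)-3-(trityloxy)propan-2-yl]-5-methoxybenzoate F6. Ring closure with KN(SiMe3)2 would give methyl (2R,3S)-7-methoxy-2-(3,4,5-trimethoxyphenyl)-3-(trityloxymethyl)-2,3-dihydrobenzofuran-5-carboxylate F7. Formic acid in ether would remove the trityl group to give methyl (2R,3S)-3-(hydroxymethyl)-7-methoxy-2-(3,4,5-trimethoxyphenyl)-2,3-dihydrobenzofuran-5-carboxylate F8. Silylation (i-Pr3SiCl, imidazole) would give 16.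

**Step 3.**
- What may go wrong: incomplete exchange of catechol for the hindered tertiary diol, and hydrolysis or protodeboronation of the sensitive catechol ester before the exchange is complete.
- Fallback (sets out from 4, returns at 6): go through an isolated boronic acid. Hydroboration of 4 with pinacolborane catalysed by Cp2Zr(H)Cl would give (E)-triisopropyl{[3-(4,4,5,5-tetramethyl-1,3,2-dioxaborolan-2-yl)prop-2-en-1-yl]oxy}silane F9. NaIO4 and NH4OAc in acetone–H2O would cleave the pinacol to give (E)-[3-(triisopropylsilyloxy)prop-1-en-1-yl]boronic acid F10. Condensation of F10 with 2 over MgSO4 would give 6.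

**Step 7.**
- What may go wrong: slow oxidation of the hindered boronic ester under mild conditions, so that stronger base becomes necessary and the methyl ester is saponified.
- Fallback (sets out from 14, returns at 15): accept the hydrolysis and restore the ester. NaOH and H2O2 in THF–H2O would give 4-fluoro-3-[(1R,2S)-1-hydroxy-1-(3,4,5-trimethoxyphenyl)-3-(triisopropylsilyloxy)propan-2-yl]-5-methoxybenzoic acid F11. Selective O-methylation of the carboxylate (MeI, KHCO3, DMF) would give 15.

## Further compounds

F1 | step 6 | methyl 3-(2-tert-butoxy-2-oxoethyl)-4-fluoro-5-methoxybenzoate | COc1cc(C(=O)OC)cc(CC(=O)OC(C)(C)C)c1F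
F2 | step 6 | 2-[2-fluoro-3-methoxy-5-(methoxycarbonyl)phenyl]acetic acid | COc1cc(C(=O)OC)cc(CC(=O)O)c1F
F3 | step 6 | methyl 3-{2-[(4R)-4-benzyl-2-oxooxazolidin-3-yl]-2-oxoethyl}-4-fluoro-5-methoxybenzoate | COc1cc(C(=O)OC)cc(CC(=O)N2[C@H](Cc3ccccc3)COC2=O)c1F
F4 | step 6 | methyl 3-[(2R,3R)-1-[(4R)-4-benzyl-2-oxooxazolidin-3-yl]-3-hydroxy-1-oxo-3-(3,4,5-trimethoxyphenyl)propan-2-yl]-4-fluoro-5-methoxybenzoate | COc1cc([C@H](O)[C@H](C(=O)N3[C@H](Cc4ccccc4)COC3=O)c2cc(C(=O)OC)cc(OC)c2F)cc(OC)c1OC
F5 | step 6 | methyl 3-[(1R,2S)-1,3-dihydroxy-1-(3,4,5-trimethoxyphenyl)propan-2-yl]-4-fluoro-5-methoxybenzoate | COc1cc([C@H](O)[C@H](CO)c2cc(C(=O)OC)cc(OC)c2F)cc(OC)c1OC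
F6 | step 8 | methyl 4-fluoro-3-[(1R,2S)-1-hydroxy-1-(3,4,5-trimethoxyphenyl)-3-(trityloxy)propan-2-yl]-5-methoxybenzoate | COc1cc([C@H](O)[C@H](COC(c2ccccc2)(c2ccccc2)c2ccccc2)c2cc(C(=O)OC)cc(OC)c2F)cc(OC)c1OC
F7 | step 8 | methyl (2R,3S)-7-methoxy-2-(3,4,5-trimethoxyphenyl)-3-(trityloxymethyl)-2,3-dihydrobenzofuran-5-carboxylate | COc1cc([C@@H]2Oc3c(OC)cc(C(=O)OC)cc3[C@H]2COC(c2ccccc2)(c2ccccc2)c2ccccc2)cc(OC)c1OC
F8 | step 8 | methyl (2R,3S)-3-(hydroxymethyl)-7-methoxy-2-(3,4,5-trimethoxyphenyl)-2,3-dihydrobenzofuran-5-carboxylate | COc1cc([C@@H]2Oc3c(OC)cc(C(=O)OC)cc3[C@H]2CO)cc(OC)c1OC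
F9 | step 3 | (E)-triisopropyl{[3-(4,4,5,5-tetramethyl-1,3,2-dioxaborolan-2-yl)prop-2-en-1-yl]oxy}silane | CC(C)[Si](C(C)C)(C(C)C)OC/C=C/B1OC(C)(C)C(C)(C)O1
F10 | step 3 | (E)-[3-(triisopropylsilyloxy)prop-1-en-1-yl]boronic acid | CC(C)[Si](C(C)C)(C(C)C)OC/C=C/B(O)O
F11 | step 7 | 4-fluoro-3-[(1R,2S)-1-hydroxy-1-(3,4,5-trimethoxyphenyl)-3-(triisopropylsilyloxy)propan-2-yl]-5-methoxybenzoic acid | COc1cc([C@H](O)[C@H](CO[Si](C(C)C)(C(C)C)C(C)C)c2cc(C(=O)O)cc(OC)c2F)cc(OC)c1OC
A1 | alternative 1 | 4-[(2R,3S)-5-bromo-7-methoxy-3-(triisopropylsilyloxymethyl)-2,3-dihydrobenzofuran-2-yl]-2,6-dimethoxyphenol | COc1cc([C@@H]2Oc3c(OC)cc(Br)cc3[C@H]2CO[Si](C(C)C)(C(C)C)C(C)C)cc(OC)c1O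
A2 | alternative 1 | 4-bromo-2-[(2S)-1-(4-hydroxy-3,5-dimethoxyphenyl)-3-(triisopropylsilyloxy)propan-2-yl]-6-methoxyphenol | COc1cc(C[C@H](CO[Si](C(C)C)(C(C)C)C(C)C)c2cc(Br)cc(OC)c2O)cc(OC)c1O
A3 | alternative 2 | methyl (2R,3S)-7-bromo-2-(3,4,5-trimethoxyphenyl)-3-(triisopropylsilyloxymethyl)-2,3-dihydrobenzofuran-5-carboxylate | COc1cc([C@@H]2Oc3c(Br)cc(C(=O)OC)cc3[C@H]2CO[Si](C(C)C)(C(C)C)C(C)C)cc(OC)c1OC
A4 | alternative 2 | tert-butyldimethyl{[(4S,5R)-5-(3,4,5-trimethoxyphenyl)-4-(triisopropylsilyloxymethyl)-4,5-dihydrofuran-2-yl]oxy}silane | COc1cc([C@@H]2OC(O[Si](C)(C)C(C)(C)C)=C[C@H]2CO[Si](C(C)C)(C(C)C)C(C)C)cc(OC)c1OC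
A5 | alternative 2 | methyl 3-bromo-2-oxo-2H-pyran-5-carboxylate (methyl 3-bromocoumalate) | COC(=O)C1=COC(=O)C(Br)=C1
A6 | alternative 3 | methyl (2R,3S)-7-methoxy-3-[(2,2,6,6-tetramethylpiperidin-1-yloxy)methyl]-2-(3,4,5-trimethoxyphenyl)-2,3-dihydrobenzofuran-5-carboxylate | COc1cc([C@@H]2Oc3c(OC)cc(C(=O)OC)cc3[C@H]2CON4C(C)(C)CCCC4(C)C)cc(OC)c1OC
A7 | alternative 3 | methyl 3-iodo-5-methoxy-4-{[(1R)-1-(3,4,5-trimethoxyphenyl)prop-2-en-1-yl]oxy}benzoate | COc1cc([C@@H](C=C)Oc2c(I)cc(C(=O)OC)cc2OC)cc(OC)c1OC
A8 | alternative 3 | 2,2,6,6-tetramethylpiperidin-1-oxyl (TEMPO) | CC1(C)CCCC(C)(C)N1[O]
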